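I began with a balance.

common to all: free catalyst 88 mM; impurity 9.8 mM

|  | substrate | coupling partner | remark | time |
|---|---|---|---|---|
| elm | 0.089 M | 2 M | run made earlier |  |
| maple | 0.59 M | 2 M | run made earlier |  |
| violet | 0.10 M | 2.00 M |  | 1.5 h |
| green | 0.20 M | 2.00 M |  | 1.5 h |
| blue | 0.40 M | 2.00 M |  | 1.5 h |
| red | 0.80 M | 2.00 M |  | 1.5 h |

| elm: time / min | elm: target / % | maple: time / min | maple: target / % |
|---|---|---|---|
| 3.00 | 1.6 | 4.00 | 2.1 |
| 8.00 | 8.4 | 6.00 | 4.7 |
| 15.0 | 19.9 | 10.0 | 10.1 |
| 25.0 | 33.1 | 15.0 | 16.2 |
| 30.0 | 38.7 | 25.0 | 25.8 |
| 50.0 | 58.3 | 50.0 | 49.2 |

(scatter of a reading: 0.5 percentage points)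

- what was read earlier has a scatter of 0.5 percentage points, one standard deviation
- "hardly changes" means that all values lie within two and a half points (for a concentration: within two and a half percent of the largest)

1. amount of target at the end, in percent of the substrate charged for violet, green, blue, red, in this order
2. the shape of the row from first to last (falls all the way / falls, then rises / rises, then falls / hardly changes / rises all the way)

Against the coupling partner, the substrate was the limiting reagent. I assumed that one coupling partner is lost per substrate lost, so c_partner falls from its charge by what c_substrate has lost. Full conversion then takes a fixed share of the partner. For red this partner draw is 40.0 %, the substrate charge over the partner charge, and for violet it is 5.00 %.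

The bench rule says that a partner charged at ten times the substrate, as in green, may be taken as constant. The reaction is then pseudo-first-order, with one time constant, and at fixed catalyst and impurity charges the percentage reached at a given time does not depend on the substrate charge. I applied this to elm, whose partner stood at 22.5 times its substrate. I took the share not yet read as target to stand for the unreacted substrate; its fall between 15.0 min and 50.0 min in the elm readings gave a time constant of 53.6 min, and carrying that on to 1.5 h gave my estimate of 80.2 % for violet.

But the partner stands at 5.00 times the substrate in blue and 2.50 times in red, and maple, at 3.39, lies under the border of ten times as well. At 50.0 min maple read 49.2 % against 58.3 % for elm, a gap of 9.1 percentage points with a scatter of 0.5 points. So I kept 80.2 % for violet and expected the row to fall all the way. Red's draw is larger than maple's 29.5 %, so I expected red to lie more than that gap below violet.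

The forecast gave 81 %, 79.5 %, 76.5 % and 70 %, a row that falls all the way, with a violet value above my own, and it read the runs as a sign of “mild saturation in substrate”.

The flask gave 79.4 %, 77.8 %, 74.4 % and 67.6 %, so the row falls all the way.

    coupling partner + free catalyst ⇌ catalyst intermediate A (K = 0.480 M⁻¹, k = 0.800 M⁻¹ min⁻¹)
    substrate + catalyst intermediate A → catalyst intermediate B (k = 0.500 M⁻¹ min⁻¹)
    catalyst intermediate B ⇌ by-product + catalyst intermediate C (K = 2.30 M, k = 0.770 min⁻¹)
    catalyst intermediate C → free catalyst + target (k = 0.980 min⁻¹)
    free catalyst + impurity → spent catalyst (k = 1700 M⁻¹ min⁻¹)

After 1.50 h, red still held 31 % of its substrate, and the draw turns the lost substrate into 72.4 % of the partner charge left. Catalyst intermediate A also holds partner, and it stood at 30.6 % of the catalyst charged, which brings the figure to 71.2 %; red held 71 %. For violet, the same balance with 20 % of the substrate left and 41.6 % of the catalyst in catalyst intermediate A gives 94.2 %, and violet held 94 %.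

Readings and results are calculated with constants of no real substance; scatter was added.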